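**Retrosynthetic overview**

1. Target ⇐ ester demethylation, amide → CHO, Luche reduction and α-methylenation of 15-ketone 28; five-membered ring B ⇐ Wolff contraction of a six-membered ring B precursor (C7 extruded as the C6 ester); ring D ⇐ 5-exo radical closure C16–C13 after an aldol at C8.
2. Ring A ⇐ Ireland–Claisen ring contraction (C1–C10) of tricyclic lactone 14; 14 ⇐ Diels–Alder reaction of lactone 9 (dienophile C5=C10) with silyloxy diene 13 (ring C preformed), which sets C5 and C9.
3. Enabling feature: the C20 carbon on C10 and C3 of ring A are 1,5-related (C20–C10–C5–C4–C3), so ring A can be carried as the δ-lactone C20(=O)–O–C3 with the C2=C1 vinyl group on C3. Enolization at C10 gives the array C10=C20–O–C3–C2=C1, whose [3,3] shift forms C1–C10, turns C20 into the angular carboxyl and passes the C3 configuration on to quaternary C10.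
4. Lactone 9 ⇐ acrylate ring-closing metathesis ⇐ (2S,3R)-alcohol 6 ⇐ asymmetric allylboration of acrolein (C3 and C4 set; source of absolute configuration).
5. Ring order: C (step 5), temporary lactone (step 4), six-membered ring B precursor (step 7), A (step 8), D (step 10), B by contraction (step 13).

Key step: step 8

Remark: gibberellane atom numbers are used throughout; compounds 18 to 27 are carried as C15 epimers because C15 becomes a ketone in step 15; 2-(phenylselanyl)acetaldehyde (17) is treated as purchasable (otherwise one step from bromoacetaldehyde diethyl acetal).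

**Route**

Step 1
Reactants: 1 2-allyl-4,4,5,5-tetramethyl-1,3,2-dioxaborolane; 2 methyl methacrylate
Product: 3 methyl (E)-2-methyl-4-(4,4,5,5-tetramethyl-1,3,2-dioxaborolan-2-yl)but-2-enoate
Conditions: second-generation Grubbs catalyst (2 mol %), excess 2, CH2Cl2, 40 °C
Reagents that add atoms: none
Why: Olefin cross-metathesis of a terminal allylboronate with a methacrylate is well precedented and should give the thermodynamically preferred (E)-trisubstituted enoate, in which CH2B is trans to the ester.

Step 2
Reactants: 3 methyl (E)-2-methyl-4-(pinacolboryl)but-2-enoate; 4 acrolein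
Product: 6 methyl (2S,3R)-2-ethenyl-3-hydroxy-2-methylpent-4-enoate, via pinacol borate ester 5 (not isolated)
Conditions: (S)-3,3′-bis(2,4,6-triisopropylphenyl)-1,1′-binaphthalene-2,2′-diyl hydrogen phosphate (5 mol %), 4 Å molecular sieves, toluene, −30 °C; then aq. NaHCO3
Reagents that add atoms: none
Why: Proposed new method: the γ,γ-disubstituted allylboronate should add to the acid-activated aldehyde through a closed six-membered chair transition state with the (E)-ester equatorial and the methyl axial, so that the C3/C4 relative configuration follows from the alkene geometry, while the chiral phosphoric acid (antipode chosen for Si-face attack on acrolein, proposed to be the (S)-acid) sets (3R); the closest known reaction type is the chiral-phosphoric-acid-catalysed allylboration of aldehydes with allyl and crotyl pinacol boronates, which has not been shown for a γ-alkoxycarbonyl allylboronate.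

Step 3
Reactants: 6 methyl (2S,3R)-2-ethenyl-3-hydroxy-2-methylpent-4-enoate; 7 acryloyl chloride
Product: 8 methyl (2S,3R)-2-ethenyl-2-methyl-3-(prop-2-enoyloxy)pent-4-enoate
Conditions: iPr2NEt, 4-(dimethylamino)pyridine (cat.), CH2Cl2, −20 to 0 °C
Reagents that add atoms: none
Why: Amine-catalysed O-acylation of a hindered secondary alcohol with an acid chloride is routine and touches no stereocentre.

Step 4
Reactants: 8 methyl (2S,3R)-2-ethenyl-2-methyl-3-(prop-2-enoyloxy)pent-4-enoate
Product: 9 methyl (2R,3S)-2-ethenyl-3-methyl-6-oxo-3,6-dihydro-2H-pyran-3-carboxylate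
Conditions: second-generation Grubbs catalyst (5 mol %), CH2Cl2 (0.005 M), 40 °C
Reagents that add atoms: none
Why: Ring-closing metathesis of the acrylate with the vinyl group on C4 should close the six-membered α,β-unsaturated δ-lactone in preference to the strained butenolide that the C3 vinyl group would give, leaving both stereocentres untouched.

Step 5
Reactants: 10 buta-1,3-diene; 11 but-3-yn-2-one
Product: 12 1-(cyclohexa-1,4-dien-1-yl)ethan-1-one
Conditions: toluene, 2,6-di-tert-butyl-4-methylphenol (trace), sealed tube, 110 °C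
Reagents that add atoms: none
Why: Thermal Diels–Alder reaction of butadiene with an ynone gives the 1,4-cyclohexadiene (ring C with its future C12=C13 bond) directly and creates no stereocentre.

Step 6
Reactants: 12 1-(cyclohexa-1,4-dien-1-yl)ethan-1-one
Product: 13 tert-butyl{[1-(cyclohexa-1,4-dien-1-yl)ethenyl]oxy}dimethylsilane
Conditions: tBuMe2SiOTf, Et3N, CH2Cl2, 0 °C
Reagents that add atoms: tert-butyldimethylsilyl trifluoromethanesulfonate, CC(C)(C)[Si](C)(C)OS(=O)(=O)C(F)(F)F
Why: Soft enolization of the enone at its methyl group with a silyl triflate and a tertiary amine is the standard way to a cross-conjugated 2-silyloxy diene and should leave the ring CH2 groups alone.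

Step 7
Reactants: 9 methyl (2R,3S)-2-ethenyl-3-methyl-6-oxo-3,6-dihydro-2H-pyran-3-carboxylate; 13 tert-butyl{[1-(cyclohexa-1,4-dien-1-yl)ethenyl]oxy}dimethylsilane
Product: 14 tricyclic lactone silyl enol ether (Diels–Alder adduct; 5β-H, 9β-H, 10β-H)
Conditions: toluene, 2,6-di-tert-butyl-4-methylphenol (trace), sealed tube, 150 °C
Reagents that add atoms: none
Why: In this Diels–Alder reaction of a 2-silyloxy diene with an unsaturated δ-lactone the nucleophilic CH2 terminus (C6) bonds to the β-carbon C5 and C9 to C10, the diene should approach the lactone face opposite to the cis-disposed C18 methyl and C3 vinyl groups (setting C5) and endo to the lactone carbonyl (placing H9 cis to H5 and H10).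

Step 8
Reactants: 14 tricyclic lactone silyl enol ether
Product: 16 tert-butyldimethylsilyl ester of the ring A-closed tricyclic acid (new C1–C10 bond; C2=C3 alkene; C20 carboxyl α on C10), via silyl ketene acetal 15 (not isolated)
Conditions: LiN(iPr)2, tBuMe2SiCl, HMPA, THF, −78 °C (in situ trapping); then toluene, 110 °C
Reagents that add atoms: tert-butyl(chloro)dimethylsilane, CC(C)(C)[Si](C)(C)Cl
Why: LiN(iPr)2 removes the only acidic C–H (H10, α to the lactone carbonyl) and in situ silylation gives ketene acetal 15, whose O–C20=C10 unit and C3 vinyl group (C2=C1) form an allyl vinyl ether that undergoes a [3,3]-sigmatropic Ireland–Claisen rearrangement on warming. The closest known reaction type is the ring-contracting ester-enolate Claisen rearrangement of alkenyl-substituted lactone silyl ketene acetals to cycloalkene carboxylates. Ring A is closed by sigmatropic ring contraction through a boat-like transition state in which C1–C10 forms as C3–O breaks, so the six-membered lactone becomes the six-membered carbocycle with a C2=C3 double bond and the lactone carbonyl becomes the angular C20 silyl ester. The only new stereocentre, quaternary C10, is controlled by C3: the tether forces suprafacial delivery of C1 to the face of C10 that carried H10, which is the face of the C3 vinyl group and of H5, and this gives the trans A/B fusion with C20 α. The step needs regioselective enolization, secured because C4 is quaternary and the silyl enol ether is inert to base, and a reachable boat transition state, secured by the cis relationship of the C3 vinyl group and H5 set in steps 2 and 7.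

Step 9
Reactants: 16 silyl ester of the ring A-closed tricyclic acid; 17 2-(phenylselanyl)acetaldehyde
Product: 18 C8 aldol adduct (C7 ketone, C15 silyl ether, C16 phenylselanyl; C15 epimers)
Conditions: (CF3SO2)2NH (5 mol %), CH2Cl2, −78 °C
Reagents that add atoms: none
Why: In this Mukaiyama aldol reaction, catalysed by the silyl triflimide formed in situ and ending with silyl transfer to the aldolate oxygen, the tetrasubstituted enol ether carbon C8 should be attacked on its β face, because the α face is shielded by the axial C20 silyl ester on C10, which sets the quaternary C8 with C15 cis to H9.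

Step 10
Reactants: 18 C8 aldol adduct
Product: 19 tetracyclic ketone with ring D closed (C16–C13 bond; C15 silyl ether)
Conditions: Bu3SnH, azobis(isobutyronitrile) (cat.), benzene (0.05 M), 80 °C
Reagents that add atoms: none
Why: Tin-hydride-mediated 5-exo-trig radical cyclization of the primary C16 radical onto C13 of the ring C alkene is the kinetically preferred mode, and because the C15–C16 tether sits on the β face of C8 it can only give the β-bridged bicyclo[3.2.1]octane, which sets C13.

Step 11
Reactants: 19 tetracyclic ketone silyl ester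
Product: 21 C20 N-methoxy-N-methylamide, via acid chloride 20 (not isolated)
Conditions: (COCl)2, DMF (cat.), CH2Cl2, 0 °C to rt; then MeNH(OMe)·HCl, pyridine, 0 °C to rt
Reagents that add atoms: N,O-dimethylhydroxylamine hydrochloride, CNOC.Cl
Why: Silyl esters are converted by oxalyl chloride and catalytic DMF into acid chlorides under neutral conditions, and acylation of the hydroxylamine gives an amide that keeps C20 distinct from the two methyl esters without touching any stereocentre.

Step 12
Reactants: 21 C20 N-methoxy-N-methylamide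
Product: 24 C6 diazo C7 ketone, via lithium enolate 22 (not isolated), via trifluoroacetyl ketone 23 (not isolated)
Conditions: LiN(SiMe3)2, THF, −78 °C; then CF3CO2CH2CF3; then MeSO2N3, Et3N, H2O, MeCN, rt
Reagents that add atoms: methanesulfonyl azide, CS(=O)(=O)N=[N+]=[N-]
Why: Detrifluoroacetylative diazo transfer (a Regitz-type reaction) is regiospecific here because the C7 ketone can enolize only towards C6, C8 and C10 being quaternary.

Step 13
Reactants: 24 C6 diazo C7 ketone
Product: 26 ring-contracted C7 methyl ester (five-membered ring B; 6β-CO2Me), via ketene 25 (not isolated)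
Conditions: hν (365 nm), MeOH, 0 °C; then NaOMe (cat.), MeOH, rt
Reagents that add atoms: methanol, CO
Why: Photochemical Wolff rearrangement of a cyclic α-diazo ketone contracts the ring by migration of C8 from C7 to C6 with retention at C8, methanol traps the ketene as the C7 methyl ester, and methoxide equilibration should leave that ester trans to the C5–C4 bond (6β).

Step 14
Reactants: 26 ring-contracted diester with C2=C3
Product: 27 ring A-saturated diester amide
Conditions: H2 (1 atm), Pd/C, EtOAc, rt
Reagents that add atoms: none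
Why: Heterogeneous hydrogenation saturates the only remaining C=C bond (C2=C3) and creates no stereocentre.

Step 15
Reactants: 27 ring A-saturated diester amide (C15 silyl ether)
Product: 28 C15 ketone
Conditions: CrO3, H2SO4, H2O, acetone, 0 °C to rt
Reagents that add atoms: none
Why: Chromic acid cleaves the secondary silyl ether and oxidizes the liberated alcohol in one operation, converging both C15 epimers to the ketone.

Step 16
Reactants: 28 C15 ketone
Product: 29 15-oxo-16-methylene enone
Conditions: (CH2O)n, N-methylanilinium trifluoroacetate, THF, reflux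
Reagents that add atoms: formaldehyde (from paraformaldehyde), C=O
Why: Amine-salt-mediated Mannich-type α-methylenation is regiospecific because C16 is the only enolizable position of the C15 ketone.

Step 17
Reactants: 29 15-oxo-16-methylene enone
Product: 30 15β-hydroxy-16-methylene diester amide
Conditions: NaBH4, CeCl3·7H2O, MeOH, −78 °C
Reagents that add atoms: none
Why: In this Luche 1,2-reduction hydride should attack C15 from the exo face (the side of the one-carbon bridge C14), the endo face being blocked by H9 and the C11 hydrogens, which gives the 15β-alcohol while the amide and esters stay intact.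

Step 18
Reactants: 30 15β-hydroxy-16-methylene diester amide
Product: 32 target gibberellin dimethyl ester (C20 aldehyde), via zirconated hemiaminal 31 (not isolated)
Conditions: Cp2Zr(H)Cl (3.5 equiv), THF, rt; then H2O, silica gel
Reagents that add atoms: none
Why: Hydrozirconation of a tertiary amide gives a stable zirconated hemiaminal that releases the aldehyde only on work-up, a reduction known to spare esters; the first equivalent is consumed by the 15-hydroxyl as its zirconium alkoxide, the hindered 1,1-disubstituted alkene should react more slowly than the amide, and no stereocentre is formed.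

Step 19
Reactants: 32 target gibberellin dimethyl ester
Product: 34 target gibberellin (15β-hydroxy C20-aldehyde 7,19-diacid), via dilithium dicarboxylate 33 (not isolated)
Conditions: LiSPr, HMPA, rt to 50 °C; then aq. HCl (pH 3)
Reagents that add atoms: none
Why: SN2 demethylation by thiolate cleaves the hindered C7 and C19 methyl esters without acyl attack, the non-enolizable C20 aldehyde adding thiolate only reversibly, and acidification gives the diacid.

**Compound list**

1 | 2-allyl-4,4,5,5-tetramethyl-1,3,2-dioxaborolane | C=CCB1OC(C)(C)C(C)(C)O1 | starting material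
2 | methyl methacrylate | C=C(C)C(=O)OC | starting material
3 | methyl (E)-2-methyl-4-(4,4,5,5-tetramethyl-1,3,2-dioxaborolan-2-yl)but-2-enoate | COC(=O)/C(C)=C/CB1OC(C)(C)C(C)(C)O1 | intermediate
4 | acrolein | C=CC=O | starting material
5 | pinacol borate ester of 6 (boron on the C3 oxygen; not isolated) | C=C[C@@H](OB1OC(C)(C)C(C)(C)O1)[C@@](C)(C(=O)OC)C=C | intermediate
6 | methyl (2S,3R)-2-ethenyl-3-hydroxy-2-methylpent-4-enoate | C=C[C@@H](O)[C@@](C)(C(=O)OC)C=C | intermediate
7 | acryloyl chloride | C=CC(=O)Cl | starting material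
8 | methyl (2S,3R)-2-ethenyl-2-methyl-3-(prop-2-enoyloxy)pent-4-enoate | C=CC(=O)O[C@H](C=C)[C@@](C)(C(=O)OC)C=C | intermediate
9 | methyl (2R,3S)-2-ethenyl-3-methyl-6-oxo-3,6-dihydro-2H-pyran-3-carboxylate (lactone C20(=O)–O–C3 with C5=C10) | O=C1C=C[C@](C)(C(=O)OC)[C@@H](C=C)O1 | intermediate
10 | buta-1,3-diene | C=CC=C | starting material
11 | but-3-yn-2-one | CC(=O)C#C | starting material
12 | 1-(cyclohexa-1,4-dien-1-yl)ethan-1-one | CC(=O)C1=CCC=CC1 | intermediate
13 | tert-butyl{[1-(cyclohexa-1,4-dien-1-yl)ethenyl]oxy}dimethylsilane | C=C(O[Si](C)(C)C(C)(C)C)C1=CCC=CC1 | intermediate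
14 | Diels–Alder adduct: δ-lactone C20(=O)–O–C3 cis-fused at C5/C10 to the six-membered ring B precursor with C7 silyl enol ether (C7=C8), ring C 12-ene; H5, H9, H10, C3 vinyl and C18 methyl β, C19 ester α | O=C1O[C@H](C=C)[C@@](C)(C(=O)OC)[C@H]2CC(O[Si](C)(C)C(C)(C)C)=C3CC=CC[C@H]3[C@@H]12 | intermediate
15 | silyl ketene acetal of 14 (C10=C20(OSi); not isolated) | CC(C)(C)[Si](C)(C)OC1=C2[C@@H]3CC=CCC3=C(O[Si](C)(C)C(C)(C)C)C[C@@H]2[C@](C)(C(=O)OC)[C@@H](C=C)O1 | intermediate
16 | ring A-closed tricycle: trans A/B, 2-ene, C20 tert-butyldimethylsilyl ester α on C10, C19 methyl ester α, C7 silyl enol ether, 12-ene | CC(C)(C)[Si](C)(C)OC(=O)[C@@]12CC=C[C@@](C)(C(=O)OC)[C@H]1CC(O[Si](C)(C)C(C)(C)C)=C1CC=CC[C@H]12 | intermediate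
17 | 2-(phenylselanyl)acetaldehyde | O=CC[Se]c1ccccc1 | starting material
18 | C8 aldol adduct: C7 ketone, C8 quaternary with β-C15H(OSi)–C16H2SePh (C15 epimers), 2-ene, 12-ene | CC(C)(C)[Si](C)(C)OC(=O)[C@@]12CC=C[C@@](C)(C(=O)OC)[C@H]1CC(=O)[C@@]1(C(O[Si](C)(C)C(C)(C)C)C[Se]c3ccccc3)CC=CC[C@H]12 | intermediate
19 | tetracycle with ring D closed (bicyclo[3.2.1]octane, C15 silyl ether), C7 ketone, C20 silyl ester, 2-ene | CC(C)(C)[Si](C)(C)OC(=O)[C@@]12CC=C[C@@](C)(C(=O)OC)[C@H]1CC(=O)[C@]13C(O[Si](C)(C)C(C)(C)C)C[C@@H](C3)CC[C@H]12 | intermediate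
20 | C20 acid chloride of 19 (not isolated) | ClC(=O)[C@@]12CC=C[C@@](C)(C(=O)OC)[C@H]1CC(=O)[C@]13C(O[Si](C)(C)C(C)(C)C)C[C@@H](C3)CC[C@H]12 | intermediate
21 | C20 N-methoxy-N-methylamide, C7 ketone, C15 silyl ether, 2-ene | CON(C)C(=O)[C@@]12CC=C[C@@](C)(C(=O)OC)[C@H]1CC(=O)[C@]13C(O[Si](C)(C)C(C)(C)C)C[C@@H](C3)CC[C@H]12 | intermediate
22 | lithium C6=C7 enolate of 21 (not isolated) | CON(C)C(=O)[C@@]12CC=C[C@@](C)(C(=O)OC)[C@H]1C=C(O[Li])[C@]13C(O[Si](C)(C)C(C)(C)C)C[C@@H](C3)CC[C@H]12 | intermediate
23 | C6 trifluoroacetyl derivative of 21 (not isolated) | CON(C)C(=O)[C@@]12CC=C[C@@](C)(C(=O)OC)[C@H]1C(C(=O)C(F)(F)F)C(=O)[C@]13C(O[Si](C)(C)C(C)(C)C)C[C@@H](C3)CC[C@H]12 | intermediate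
24 | C6 diazo C7 ketone | CON(C)C(=O)[C@@]12CC=C[C@@](C)(C(=O)OC)[C@H]1C(=[N+]=[N-])C(=O)[C@]13C(O[Si](C)(C)C(C)(C)C)C[C@@H](C3)CC[C@H]12 | intermediate
25 | ring-contracted ketene (C6=C7=O; not isolated) | CON(C)C(=O)[C@@]12CC=C[C@@](C)(C(=O)OC)[C@H]1C(=C=O)[C@]13C(O[Si](C)(C)C(C)(C)C)C[C@@H](C3)CC[C@H]12 | intermediate
26 | gibberellane skeleton: 7,19-dimethyl ester (6β), C20 N-methoxy-N-methylamide, C15 silyl ether, 2-ene | CON(C)C(=O)[C@@]12CC=C[C@@](C)(C(=O)OC)[C@H]1[C@H](C(=O)OC)[C@]13C(O[Si](C)(C)C(C)(C)C)C[C@@H](C3)CC[C@H]12 | intermediate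
27 | 2,3-dihydro derivative of 26 | CON(C)C(=O)[C@@]12CCC[C@@](C)(C(=O)OC)[C@H]1[C@H](C(=O)OC)[C@]13C(O[Si](C)(C)C(C)(C)C)C[C@@H](C3)CC[C@H]12 | intermediate
28 | 15-ketone (7,19-dimethyl ester, C20 amide) | CON(C)C(=O)[C@@]12CCC[C@@](C)(C(=O)OC)[C@H]1[C@H](C(=O)OC)[C@]13C(=O)C[C@@H](C3)CC[C@H]12 | intermediate
29 | 15-oxo-16-methylene enone | CON(C)C(=O)[C@@]12CCC[C@@](C)(C(=O)OC)[C@H]1[C@H](C(=O)OC)[C@]13C(=O)C(=C)[C@@H](C3)CC[C@H]12 | intermediate
30 | 15β-hydroxy-16-methylene 7,19-dimethyl ester C20 amide | CON(C)C(=O)[C@@]12CCC[C@@](C)(C(=O)OC)[C@H]1[C@H](C(=O)OC)[C@]13[C@H](O)C(=C)[C@@H](C3)CC[C@H]12 | intermediate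
31 | zirconated hemiaminal at C20 carrying the C15 zirconium alkoxide (cyclopentadienyl rings drawn η1; not isolated) | CON(C)C(O[Zr](Cl)(C1C=CC=C1)C1C=CC=C1)[C@@]12CCC[C@@](C)(C(=O)OC)[C@H]1[C@H](C(=O)OC)[C@]13[C@H](O[Zr](Cl)(C4C=CC=C4)C4C=CC=C4)C(=C)[C@@H](C3)CC[C@H]12 | intermediate
32 | 7,19-dimethyl ester of the target gibberellin (C20 aldehyde, 15β-hydroxy, 16-methylene) | O=C[C@@]12CCC[C@@](C)(C(=O)OC)[C@H]1[C@H](C(=O)OC)[C@]13[C@H](O)C(=C)[C@@H](C3)CC[C@H]12 | intermediate
33 | dilithium 7,19-dicarboxylate of the target gibberellin (not isolated) | [Li+].[Li+].O=C[C@@]12CCC[C@@](C)(C(=O)[O-])[C@H]1[C@H](C(=O)[O-])[C@]13[C@H](O)C(=C)[C@@H](C3)CC[C@H]12 | intermediate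
34 | target gibberellin: 15β-hydroxy-16-methylene C20 gibberellin with C20 aldehyde and 7,19-dicarboxylic acid (4β-methyl, 5β-H, 6β-CO2H, 9β-H; C19 and C20 α) | O=C[C@@]12CCC[C@@](C)(C(=O)O)[C@H]1[C@H](C(=O)O)[C@]13[C@H](O)C(=C)[C@@H](C3)CC[C@H]12 | target

**Step count**

Total step count: 19. Longest linear sequence: 17 steps (steps 1 to 4 and 7 to 19; steps 5 and 6 make the diene).

**Steps most likely to fail**

Step 2 (Proposed new method). The ester-bearing allylboronate may react so slowly that the uncatalysed background reaction competes and facial selectivity is lost, or it may scramble its alkene geometry by a 1,3-boryl shift, which would erode the C3/C4 relative configuration.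

Step 7. The β-carbon C5 of the dienophile is flanked by the quaternary C4, so the cycloaddition may need temperatures at which the skipped diene isomerizes or aromatizes, and endo and facial selectivity may be incomplete. The fallback sets out from 9 and 13 and comes back at 14 by a stepwise polar annulation at low temperature. (CF3SO2)2NH (2 mol %) in CH2Cl2 at −78 °C should trigger a Mukaiyama–Michael addition of C6 to C5 with silyl transfer to give the lactone silyl ketene acetal F1. F1 then closes the C9–C10 bond by a second, intramolecular Mukaiyama–Michael addition onto the newly formed enone, the silyl group returning to the C7 oxygen to give 14.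

Step 8. Removal of the ring-fusion proton H10 may be slow, the lactone enolate may fragment to a ketene with loss of the C3 alkoxide before it is silylated, or the boat transition state next to the quaternary C4 may demand temperatures at which the ketene acetal decomposes. The fallback sets out from 14 and comes back at 16 without any enolate. iBu2AlH (1 equiv, CH2Cl2, −78 °C) reduces the lactone to the lactol F2, and dehydration (MeSO2Cl, Et3N) gives the 2-alkenyl-3,4-dihydro-2H-pyran F3. Thermal Claisen rearrangement of F3 (o-dichlorobenzene, 190 °C) should give the C20 aldehyde F4 with the same chirality transfer from C3. Chlorite oxidation (NaClO2, NaH2PO4, 2-methylbut-2-ene, tBuOH–H2O) to the acid F5 and silylation (tBuMe2SiCl, imidazole, DMF) return 16.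

**Further compounds**

F1 | step 7 | lactone silyl ketene acetal carrying the C6–C7(=O)–cyclohexadienyl side chain on C5 | CC(C)(C)[Si](C)(C)OC1=C[C@H](CC(=O)C2=CCC=CC2)[C@](C)(C(=O)OC)[C@@H](C=C)O1
F2 | step 8 | lactol of 14 (C20 hemiacetal) | OC1O[C@H](C=C)[C@@](C)(C(=O)OC)[C@H]2CC(O[Si](C)(C)C(C)(C)C)=C3CC=CC[C@H]3[C@@H]12
F3 | step 8 | 2-alkenyl-3,4-dihydro-2H-pyran (C10=C20H–O–C3) | C1=C2[C@@H]3CC=CCC3=C(O[Si](C)(C)C(C)(C)C)C[C@@H]2[C@](C)(C(=O)OC)[C@@H](C=C)O1
F4 | step 8 | ring A-closed C20 aldehyde (C7 silyl enol ether, 2-ene, 12-ene) | O=C[C@@]12CC=C[C@@](C)(C(=O)OC)[C@H]1CC(O[Si](C)(C)C(C)(C)C)=C1CC=CC[C@H]12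
F5 | step 8 | ring A-closed C20 carboxylic acid | OC(=O)[C@@]12CC=C[C@@](C)(C(=O)OC)[C@H]1CC(O[Si](C)(C)C(C)(C)C)=C1CC=CC[C@H]12
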